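The earlier runs and the new flask are calculated for substances that don't exist.

The vessel is closed and stirred; in it single-handed L meets E and D, charged as a racemate. The flasks and readings are these:

| flask | E | D | L | remark | time |
|---|---|---|---|---|---|
| south-east | 0.12 M | 0.12 M | 0.162 M | run made earlier |  |
| east | 0.16 M | 0.16 M | 0.162 M | run made earlier |  |
| Thursday's | 0.081 M | 0.081 M | 0.0500 M |  | 3.0 h |
| Saturday's | 0.081 M | 0.081 M | 0.250 M |  | 3.0 h |
| Monday's | 0.081 M | 0.081 M | 0.0800 M |  | 3.0 h |
| Tuesday's | 0.081 M | 0.081 M | 0.162 M |  | 3.0 h |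
| Sunday's | 0.081 M | 0.081 M | 0.0400 M |  | 3.0 h |

- south-east (time / min: X / %, E / %): 3.00: 10.2, 40.6; 4.00: 9.3, 40.4; 6.00: 12.3, 36.3; 10.0: 15.9, 29.2; 15.0: 21.4, 23.2; 25.0: 27.4, 18.9; 40.0: 35.7, 15.8
- east (time / min: X / %, E / %): 5.00: 9.4, 36.8; 10.0: 16.6, 30.6; 15.0: 21.2, 27.9; 20.0: 23.2, 21.6; 25.0: 27.4, 20.4; 30.0: 28.0, 18.9; 40.0: 31.7, 15.9

(each reading ± 1 percentage point)

- the flasks put in order of amount of X, in percent of the E and D together charged, best first, at 3.0 h (Thursday's / Saturday's / Monday's / Tuesday's / Sunday's)
- the amount of X, in percent of the E and D together charged of the flask you put first, at 3.0 h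
- the amount of X, in percent of the E and D together charged of the flask you put last, at 3.0 h

Work with the fraction of E left, not with the X made. E starts at 50.0 % of the substrate, and in the south-east run it reads 29.2 % at 10.0 min. Dividing the logarithm of that fall by c(L) and the time gives a reading of 0.332 M⁻¹ min⁻¹. Call this k the E clock: at steady c(L), the fraction of E left after time t is exp(−k c(L) t), which is the pseudo-first-order form.

Turn L first. By hand, Saturday's has k c(L) t = 14.9 at its charged c(L), so the clock leaves a fraction 3.25 × 10⁻⁷ of E, and X should arrive near E's charge. Sunday's L can serve 24.7 % of the substrate if one L makes one X, so there L is the limiting reagent.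

Turn time next. The flasks stand for 3.0 h, against 40.0 min for the longest earlier reading. Over the last south-east interval X rose 8.3 percentage points while E fell 3.1 points, but the east run gives 4.3 points and 4.5 points over its last span. With a scatter of 1 point per reading, I take this only as a hint that X can gain more than E loses, and I would put Saturday's near 50.0 %, holding that ceiling loosely.

The forecast gives Saturday's > Tuesday's > Monday's > Thursday's > Sunday's, with 49.8 % first and 20.5 % last: “Saturday's has excess L, and E is essentially gone”.

The flasks give Saturday's > Tuesday's > Monday's > Thursday's > Sunday's, with 63.4 % for Saturday's and 20.6 % for Sunday's. Sunday's X is held down by the shrinking supply of L, as one part of what is missing: with L kept at its charge, that flask gives 48.9 %.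

    E ⇌ Z (K = 0.280, k = 2.60 × 10⁻⁴ s⁻¹)
    L + D → Q (k = 7.80 × 10⁻⁴ M⁻¹ s⁻¹)
    Z → J (k = 1.10 × 10⁻⁴ s⁻¹)
    D ⇌ Z (K = 0.280, k = 2.60 × 10⁻⁴ s⁻¹)
    L + E → X (k = 0.00560 M⁻¹ s⁻¹)
    Z → G (k = 3.10 × 10⁻⁵ s⁻¹)

Run the clock on Saturday's with L held at the 43 % of its charge that remains at 3.0 h, lower than at any earlier moment. You get 0.157 % of E left, yet the flask holds 2.5 %, and X stands 13 points above E's charge. So E is being refilled, from D through Z. Saturday's read at 2.0 h shows the same: with 47 % of L, the clock gives 0.897 % of E's charge, and the flask holds 4.5 % of it.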